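The pyranone of ring A is cut at C4a–C4 and O2–C3. Ring A has a single aromatic hydrogen beside its carboxyl-bearing carbon C8a, the one on C4a, since C8 is occupied by the diaryl ether oxygen; C4 and C3 with the pentyl group amount to an acylmethyl fragment. A carboxyl-guided C–H alkylation with the sulfoxonium ylide of heptan-2-one, followed by cyclodehydration in the same flask, thus makes both bonds and the ring at once. The substrate is a 2-aryloxy-4-methoxybenzoic acid whose ring B is finished and inert: two benzyl ethers, a benzyl ester and a dioxolane masking the 2-oxoheptyl ketone.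

Key step: step 10

Remarks on the chemistry
- Assumption: the target is taken as the open keto acid drawn; in solution ring B may equilibrate with its cyclic lactol.
- Ring B is numbered as in orsellinic acid throughout (C1 carboxyl, C2 and C4 oxygens, C5 diaryl ether oxygen, C6 side chain).
- The ring B carboxyl is carried as a benzyl ester. All three benzyl groups go on in one step and come off together in the last step under neutral conditions. The dioxolane is removed one step earlier, while the carboxyl is still esterified. The free 2-(2-oxoheptyl)benzoic acid of ring B therefore never meets acid or heat, which could close it to a second isocoumarin, and no carbocation is released next to a free resorcinol.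
- The C5 oxygen of ring B enters by bromination and palladium-catalysed hydroxylation, because electrophilic formylating reagents are not compatible with the ketal and the benzyl ethers.

Step 1
Reactants: 1 2,4-dihydroxy-6-methylbenzoic acid (orsellinic acid)
Product: 2 benzyl 2,4-bis(benzyloxy)-6-methylbenzoate
Conditions: BnBr (3.5 equiv), K2CO3 (4 equiv), DMF, 60 °C
Reagents that add atoms: benzyl bromide, BrCc1ccccc1
Why: Williamson O-alkylation of the carboxylate and both phenoxides in one pot; the carboxylate reacts first, which also blocks decarboxylation, and warm DMF with excess K2CO3 should bring the hydrogen-bonded 2-hydroxyl to completion.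

Step 2
Reactants: 2 benzyl 2,4-bis(benzyloxy)-6-methylbenzoate
Product: 3 benzyl 2,4-bis(benzyloxy)-5-bromo-6-methylbenzoate
Conditions: NBS (1.0 equiv), MeCN, 0 °C → rt
Reagents that add atoms: N-bromosuccinimide, O=C1CCC(=O)N1Br
Why: Electrophilic aromatic bromination; C5 is para to the C2 ether and ortho to the C4 ether and is less shielded than C3 between two benzyloxy groups, the preference that 3,5-dialkoxytoluenes show for the position next to the methyl group.

Step 3
Reactants: 4 hexanoyl chloride
Product: 5 N-methoxy-N-methylhexanamide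
Conditions: MeNH(OMe)·HCl (1.1 equiv), Et3N (2.2 equiv), CH2Cl2, 0 °C → rt
Reagents that add atoms: N,O-dimethylhydroxylamine hydrochloride, CNOC.Cl
Why: N-acylation of the hydroxylamine by the acid chloride (Weinreb amide formation), fast and clean at 0 °C.

Step 4
Reactants: 3 benzyl 2,4-bis(benzyloxy)-5-bromo-6-methylbenzoate; 5 N-methoxy-N-methylhexanamide
Product: 8 benzyl 2,4-bis(benzyloxy)-5-bromo-6-(2-oxoheptyl)benzoate, via benzylic lithium species 6 (not isolated), via lithium hemiaminal adduct 7 (not isolated)
Conditions: LiN(iPr)2 (LDA, 2.0 equiv), THF, −78 °C; then 5 (1.2 equiv), −78 °C; aq. NH4Cl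
Reagents that add atoms: none
Why: Lateral lithiation of an ortho-toluate, whose C6 methyl is acidified by the neighbouring ester, followed by Weinreb ketone synthesis; the chelated adduct 7 holds until the quench, so over-addition and enolate attack on the ester are excluded, and the amide base at −78 °C should leave the aryl bromide and the benzyl groups alone.

Step 5
Reactants: 8 benzyl 2,4-bis(benzyloxy)-5-bromo-6-(2-oxoheptyl)benzoate
Product: 9 benzyl 2,4-bis(benzyloxy)-5-bromo-6-[(2-pentyl-1,3-dioxolan-2-yl)methyl]benzoate
Conditions: Me3SiOCH2CH2OSiMe3 (3 equiv), Me3SiOTf (10 mol%), CH2Cl2, −78 → −20 °C; pyridine quench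
Reagents that add atoms: 1,2-bis(trimethylsilyloxy)ethane, C[Si](C)(C)OCCO[Si](C)(C)C
Why: Noyori ketalisation, driven by formation of hexamethyldisiloxane; it runs cold and aprotic, avoiding the hot protic acid under which a 2-(2-oxoalkyl)benzoate could close to an isocoumarin.

Step 6
Reactants: 9 benzyl 2,4-bis(benzyloxy)-5-bromo-6-[(2-pentyl-1,3-dioxolan-2-yl)methyl]benzoate
Product: 10 benzyl 2,4-bis(benzyloxy)-5-hydroxy-6-[(2-pentyl-1,3-dioxolan-2-yl)methyl]benzoate
Conditions: Pd2(dba)3 (2 mol%), tBuXPhos (8 mol%), KOH (3 equiv), 1,4-dioxane/H2O, 80 °C; then aq. NaH2PO4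
Reagents that add atoms: potassium hydroxide, [K+].[OH-]
Why: Palladium-catalysed hydroxylation of an aryl bromide with hydroxide (Buchwald-type C–O coupling); the bulky biaryl phosphine promotes C–O reductive elimination at the hindered carbon, the ketal is inert to base, and the benzyl ester is shielded from saponification by its two ortho substituents.

Step 7
Reactants: 10 benzyl 2,4-bis(benzyloxy)-5-hydroxy-6-[(2-pentyl-1,3-dioxolan-2-yl)methyl]benzoate; 11 2-fluoro-4-methoxybenzaldehyde
Product: 12 benzyl 2,4-bis(benzyloxy)-5-(2-formyl-5-methoxyphenoxy)-6-[(2-pentyl-1,3-dioxolan-2-yl)methyl]benzoate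
Conditions: Cs2CO3 (1.5 equiv), DMF, 90 °C
Reagents that add atoms: none
Why: Nucleophilic aromatic substitution (addition–elimination) of the fluoride ortho to the formyl group by the electron-rich phenoxide; the aldehyde stabilises the Meisenheimer intermediate, and the methoxy group, meta to the reacting carbon, does not deactivate it.

Step 8
Reactants: 12 benzyl 2,4-bis(benzyloxy)-5-(2-formyl-5-methoxyphenoxy)-6-[(2-pentyl-1,3-dioxolan-2-yl)methyl]benzoate
Product: 13 2-{4,6-bis(benzyloxy)-3-[(benzyloxy)carbonyl]-2-[(2-pentyl-1,3-dioxolan-2-yl)methyl]phenoxy}-4-methoxybenzoic acid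
Conditions: NaClO2, NaH2PO4, 2-methyl-2-butene, tBuOH/THF/H2O, 0 °C → rt
Reagents that add atoms: sodium chlorite, [Na+].[O-]Cl=O
Why: Pinnick oxidation of the aryl aldehyde by chlorous acid; the buffered medium should leave ketal, ester and ethers untouched, and 2-methyl-2-butene traps hypochlorous acid before it can chlorinate the electron-rich rings.

Step 9
Reactants: 14 trimethylsulfoxonium iodide; 4 hexanoyl chloride
Product: 17 1-(dimethyloxosulfuranylidene)heptan-2-one, via dimethylsulfoxonium methylide 15 (not isolated), via acylsulfoxonium chloride 16 (not isolated)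
Conditions: KOtBu (3 equiv), 14 (3 equiv), THF, reflux; then 4 (1 equiv), 0 °C → rt
Reagents that add atoms: none
Why: C-acylation of the Corey–Chaykovsky methylide by the acid chloride; a second equivalent of methylide deprotonates salt 16 to give the stabilised, storable keto ylide.

Step 10
Reactants: 13 2-{4,6-bis(benzyloxy)-3-[(benzyloxy)carbonyl]-2-[(2-pentyl-1,3-dioxolan-2-yl)methyl]phenoxy}-4-methoxybenzoic acid; 17 1-(dimethyloxosulfuranylidene)heptan-2-one
Product: 19 benzyl 2,4-bis(benzyloxy)-5-[(6-methoxy-1-oxo-3-pentyl-1H-isochromen-8-yl)oxy]-6-[(2-pentyl-1,3-dioxolan-2-yl)methyl]benzoate, via oxoheptyl acid 18 (not isolated)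
Conditions: [Cp*RhCl2]2 (4 mol%), NaOAc (1.0 equiv), 17 (1.5 equiv), CF3CH2OH, 80 °C
Reagents that add atoms: none
Why: Acetate-assisted deprotonative metalation, steered by the carboxylate of 13, places trivalent rhodium on the only free ortho carbon (C6 of the acid, the future C4a) in a five-membered rhodacycle; ylide 17 then binds through carbon, expels dimethyl sulfoxide to leave a rhodium carbene, the aryl group migrates onto the carbene carbon, and protonolysis frees keto acid 18 and the catalyst. The closest known reaction is the Cp*Rh-catalysed C–H acylmethylation and annulation of benzoic acids with sulfoxonium ylides, which gives 3-substituted isocoumarins without an external oxidant. The pyranone closes by 6-exo-trig addition of the carboxyl oxygen to the new ketone and loss of water from the lactol, favoured by conjugation of the resulting enol lactone with ring A. No stereocentre is created. The step needs site selectivity and chemoselective lactonisation: the first follows from C2 of the acid (the future C8) being substituted, so only one ortho C–H exists; the second from ring B carrying its carboxyl as a doubly flanked benzyl ester, its ketone as a dioxolane, and no C–H next to a directing group. If the warm, weakly acidic medium opens the dioxolane early, nothing is lost, because step 11 removes it anyway and a benzyl ester should not lactonise here.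

Step 11
Reactants: 19 benzyl 2,4-bis(benzyloxy)-5-[(6-methoxy-1-oxo-3-pentyl-1H-isochromen-8-yl)oxy]-6-[(2-pentyl-1,3-dioxolan-2-yl)methyl]benzoate
Product: 20 benzyl 2,4-bis(benzyloxy)-5-[(6-methoxy-1-oxo-3-pentyl-1H-isochromen-8-yl)oxy]-6-(2-oxoheptyl)benzoate
Conditions: 1 M HCl (aq)/THF, rt → 40 °C
Reagents that add atoms: water, O
Why: Acid-catalysed ketal hydrolysis through the oxocarbenium ion; isocoumarin, aryl ethers and benzyl ester are stable to dilute aqueous acid, and with the ring B carboxyl still esterified the freed ketone cannot lactonise.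

Step 12
Reactants: 20 benzyl 2,4-bis(benzyloxy)-5-[(6-methoxy-1-oxo-3-pentyl-1H-isochromen-8-yl)oxy]-6-(2-oxoheptyl)benzoate
Product: 21 beta-collatolic acid, 2,4-dihydroxy-5-[(6-methoxy-1-oxo-3-pentyl-1H-isochromen-8-yl)oxy]-6-(2-oxoheptyl)benzoic acid
Conditions: H2 (1 atm), 10% Pd/C, EtOAc, rt
Reagents that add atoms: none
Why: Catalytic hydrogenolysis of two aryl benzyl ethers and one benzyl ester, expected to be much faster than hydrogenation of the trisubstituted, conjugated C3–C4 double bond of ring A; the keto acid is released under neutral conditions, so ring B has no acid catalyst for cyclodehydration.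

Compound list
1 | 2,4-dihydroxy-6-methylbenzoic acid (orsellinic acid) | Cc1cc(O)cc(O)c1C(=O)O | starting material
2 | benzyl 2,4-bis(benzyloxy)-6-methylbenzoate | Cc1cc(OCc2ccccc2)cc(OCc2ccccc2)c1C(=O)OCc1ccccc1 | intermediate
3 | benzyl 2,4-bis(benzyloxy)-5-bromo-6-methylbenzoate | Cc1c(Br)c(OCc2ccccc2)cc(OCc2ccccc2)c1C(=O)OCc1ccccc1 | intermediate
4 | hexanoyl chloride | CCCCCC(=O)Cl | starting material
5 | N-methoxy-N-methylhexanamide | CCCCCC(=O)N(C)OC | intermediate
6 | benzylic lithium species of 3 (lithiated at the C6 methyl) | [Li]Cc1c(Br)c(OCc2ccccc2)cc(OCc2ccccc2)c1C(=O)OCc1ccccc1 | intermediate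
7 | lithium hemiaminal adduct of 6 and 5 (racemic, transient) | CCCCCC(O[Li])(N(C)OC)Cc1c(Br)c(OCc2ccccc2)cc(OCc2ccccc2)c1C(=O)OCc1ccccc1 | intermediate
8 | benzyl 2,4-bis(benzyloxy)-5-bromo-6-(2-oxoheptyl)benzoate | CCCCCC(=O)Cc1c(Br)c(OCc2ccccc2)cc(OCc2ccccc2)c1C(=O)OCc1ccccc1 | intermediate
9 | benzyl 2,4-bis(benzyloxy)-5-bromo-6-[(2-pentyl-1,3-dioxolan-2-yl)methyl]benzoate | CCCCCC1(Cc2c(Br)c(OCc3ccccc3)cc(OCc3ccccc3)c2C(=O)OCc2ccccc2)OCCO1 | intermediate
10 | benzyl 2,4-bis(benzyloxy)-5-hydroxy-6-[(2-pentyl-1,3-dioxolan-2-yl)methyl]benzoate | CCCCCC1(Cc2c(O)c(OCc3ccccc3)cc(OCc3ccccc3)c2C(=O)OCc2ccccc2)OCCO1 | intermediate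
11 | 2-fluoro-4-methoxybenzaldehyde | COc1ccc(C=O)c(F)c1 | starting material
12 | benzyl 2,4-bis(benzyloxy)-5-(2-formyl-5-methoxyphenoxy)-6-[(2-pentyl-1,3-dioxolan-2-yl)methyl]benzoate | CCCCCC1(Cc2c(Oc3cc(OC)ccc3C=O)c(OCc3ccccc3)cc(OCc3ccccc3)c2C(=O)OCc2ccccc2)OCCO1 | intermediate
13 | 2-{4,6-bis(benzyloxy)-3-[(benzyloxy)carbonyl]-2-[(2-pentyl-1,3-dioxolan-2-yl)methyl]phenoxy}-4-methoxybenzoic acid (substrate of the key step) | CCCCCC1(Cc2c(Oc3cc(OC)ccc3C(=O)O)c(OCc3ccccc3)cc(OCc3ccccc3)c2C(=O)OCc2ccccc2)OCCO1 | intermediate
14 | trimethylsulfoxonium iodide | C[S+](C)(C)=O.[I-] | starting material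
15 | dimethylsulfoxonium methylide | [CH2-][S+](C)(C)=O | intermediate
16 | dimethyl(2-oxoheptyl)sulfoxonium chloride | CCCCCC(=O)C[S+](C)(C)=O.[Cl-] | intermediate
17 | 1-(dimethyloxosulfuranylidene)heptan-2-one | CCCCCC(=O)C=S(C)(C)=O | intermediate
18 | 2-{4,6-bis(benzyloxy)-3-[(benzyloxy)carbonyl]-2-[(2-pentyl-1,3-dioxolan-2-yl)methyl]phenoxy}-4-methoxy-6-(2-oxoheptyl)benzoic acid | CCCCCC(=O)Cc1cc(OC)cc(Oc2c(OCc3ccccc3)cc(OCc3ccccc3)c(C(=O)OCc3ccccc3)c2CC2(CCCCC)OCCO2)c1C(=O)O | intermediate
19 | benzyl 2,4-bis(benzyloxy)-5-[(6-methoxy-1-oxo-3-pentyl-1H-isochromen-8-yl)oxy]-6-[(2-pentyl-1,3-dioxolan-2-yl)methyl]benzoate (product of the key step) | CCCCCc1cc2cc(OC)cc(Oc3c(OCc4ccccc4)cc(OCc4ccccc4)c(C(=O)OCc4ccccc4)c3CC3(CCCCC)OCCO3)c2c(=O)o1 | intermediate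
20 | benzyl 2,4-bis(benzyloxy)-5-[(6-methoxy-1-oxo-3-pentyl-1H-isochromen-8-yl)oxy]-6-(2-oxoheptyl)benzoate | CCCCCC(=O)Cc1c(Oc2cc(OC)cc3cc(CCCCC)oc(=O)c23)c(OCc2ccccc2)cc(OCc2ccccc2)c1C(=O)OCc1ccccc1 | intermediate
21 | beta-collatolic acid, 2,4-dihydroxy-5-[(6-methoxy-1-oxo-3-pentyl-1H-isochromen-8-yl)oxy]-6-(2-oxoheptyl)benzoic acid | CCCCCC(=O)Cc1c(Oc2cc(OC)cc3cc(CCCCC)oc(=O)c23)c(O)cc(O)c1C(=O)O | target

Total step count: 12 steps.
Longest linear sequence: 10 steps from orsellinic acid 1 (steps 1, 2, 4, 5, 6, 7, 8, 10, 11, 12); steps 3 and 9 are one-step side branches from hexanoyl chloride 4.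

The three steps most likely to fail

Step 10 (key step). C–H metalation may be slow because the bulky ortho aryloxy group twists the carboxylate out of the ring plane and crowds the metal, so that unproductive decomposition of the ylide outruns the coupling. The fallback runs the same annulation on a small acid first and forms the diaryl ether afterwards. It sets out from phenol 10 and ylide 17. Commercial 2-fluoro-4-methoxybenzoic acid (COc1ccc(C(=O)O)c(F)c1) and 17 under the conditions of step 10 should give, through 2-fluoro-4-methoxy-6-(2-oxoheptyl)benzoic acid F1 formed in the flask, 8-fluoro-6-methoxy-3-pentyl-1H-isochromen-1-one F2. Its fluoride is ortho to the lactone carbonyl, and nucleophilic aromatic substitution by the phenoxide of 10 (Cs2CO3, DMSO, 90 °C) should lead directly to 19, where the route is rejoined; steps 7 and 8 fall away.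

Step 6. Oxidative addition and C–O reductive elimination at a bromide flanked on both sides may be slow, leaving room for hydrodebromination and for hydroxide attack on the benzyl ester. The fallback forms a carbon–boron bond and oxidises it, instead of coupling with hydroxide. From bromide 9, Miyaura borylation (Pd(OAc)2, SPhos, B2pin2, KOAc, 1,4-dioxane, 90 °C) should give benzyl 2,4-bis(benzyloxy)-6-[(2-pentyl-1,3-dioxolan-2-yl)methyl]-5-(4,4,5,5-tetramethyl-1,3,2-dioxaborolan-2-yl)benzoate F3. Oxidation with NaBO3·4H2O in THF/water at room temperature then returns to phenol 10 without strong base.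

Step 12. Saturation of the C3–C4 double bond of the ring A enol lactone may compete with benzyl cleavage once the more reactive groups are gone. The fallback is a Lewis-acid debenzylation without hydrogen. From 20, BCl3 with pentamethylbenzene as cation scavenger (CH2Cl2, −78 → 0 °C) should cleave both aryl benzyl ethers and the benzyl ester and, after a cold aqueous quench, give 21. The ring A methyl ether is not chelated to a carbonyl group and should survive. No new compound lies on this path.

Further compounds
F1 | step 10 | 2-fluoro-4-methoxy-6-(2-oxoheptyl)benzoic acid | CCCCCC(=O)Cc1cc(OC)cc(F)c1C(=O)O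
F2 | step 10 | 8-fluoro-6-methoxy-3-pentyl-1H-isochromen-1-one | CCCCCc1cc2cc(OC)cc(F)c2c(=O)o1
F3 | step 6 | benzyl 2,4-bis(benzyloxy)-6-[(2-pentyl-1,3-dioxolan-2-yl)methyl]-5-(4,4,5,5-tetramethyl-1,3,2-dioxaborolan-2-yl)benzoate | CCCCCC1(Cc2c(B3OC(C)(C)C(C)(C)O3)c(OCc3ccccc3)cc(OCc3ccccc3)c2C(=O)OCc2ccccc2)OCCO1
F0 | step 12 | none | none
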